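## The problem

The target is an isocoumarin (ring A fused to a 3-pentylpyranone) whose C8 carries, through an ether oxygen, a second arene (ring B: C1' on oxygen, C2' OH, C4' OMe, C6' pentyl). The central difficulty is this diaryl ether. Its oxygen sits between C8, which is ortho to the lactone carbon C1 on C8a, and C1', which is flanked by a hydroxyl and a pentyl chain, so a direct aryl–oxygen coupling is hindered on both partners. There are no stereocentres, so every control problem is regiochemical. Three phenolic oxygens must end up differentiated (free 6-OH and 2'-OH, methylated 4'-O), the two pentyl chains must sit at C3 and C6', and the C6 oxygen must be placed meta to both C8 and C4a. The sensitive parts are the enol lactone (opened by hydroxide or alkoxide, and its C3=C4 bond is exposed under hydrogenolysis), the electron-rich ring B, and, in the route chosen here, a terminal aryl ynol ether. The enabling feature is the pattern on ring A: the carboxyl carbon C1 on C8a is ortho to the aryloxy carbon C8, C7 is unsubstituted and C4a carries a one-carbon branch (C4). This is what results when an aryl ethynyl ether (C7, C8) adds across a 4-methyl-2-pyranone-3-carboxylate (C8a, C4a, C5, C6) and the adduct loses CO2, so the hindered oxygen is already bonded to ring B before ring A exists.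

## Retrosynthesis

**Target 27 to keto ester 25 (through 26).** The enol lactone bond O2–C1 and the two acetal C–O bonds of the MOM groups are cut. Enol lactonisation of an ortho-(2-oxoalkyl)benzoate is the most direct entry to a 3-alkylisocoumarin, and two MOM acetals allow one acid treatment to deprotect and close the ring. Benzyl ethers were rejected because they would need hydrogenolysis beside the C3=C4 bond and would offer unhindered aryl C–H bonds to the iridium catalyst used earlier. Precursor 25 is an open-chain ester with no heterocycle. The forward step must close the six-membered enol lactone faster than the seven-membered aryl ester that the liberated ring B phenol of 26 could form.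

**25 to toluate 21 and amide 22 (through 23 and 24).** The C3–C4 bond between the benzylic carbon and the ketone carbon is cut. The benzylic methyl group comes free of charge from the cycloaddition, whereas an alkyne-cyclisation approach to the lactone would need a halogen at C4a instead. Precursor 21 is six carbons smaller. The forward reaction needs benzylic deprotonation without attack on the ester, and an acyl donor that cannot add twice.

**21 to phenol 20 to benzoate 18 (through boronate 19).** The C6–O bond is cut back to a C–H bond. On 18 the ring A C–H para to the ester is the only one with two hydrogen neighbours, and both ring B C–H bonds are flanked by two substituents, so a sterically governed iridium-catalysed borylation has a single site. Doing this before the side chain is built keeps the ketone and the enol lactone away from the catalyst and lets the new phenol take the same MOM group as ring B. Carrying the oxygen on the pyranone instead would change the electronic bias of the diene. The forward sequence needs an oxidation that spares the ester and the acetal.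

**18 to ynol ether 12 and pyranone 16 (through 17); the key disconnection.** The C6–C7 and C8–C8a bonds are cut and the lactone bridge of 16 is formally restored. The neighbouring cut at the aryl–oxygen bond would require coupling two ortho-substituted arenes. Here the oxygen is already on ring B and ring A is built around it. The precursors are a fully substituted ring B alkyne and a small heterocycle. The forward reaction needs one regiochemistry (aryloxy ortho to ester), and cycloaddition faster than self-reaction of 12.

**12 to dichlorovinyl ether 9 to phenol 7 and trichloroethylene 8 (through 10 and 11).** The O–C(sp) bond is traced back to an O–C(sp2) bond made by adding the phenoxide of 7 to the two-carbon unit of 8. Two eliminations then give the alkyne. This puts the hindered oxygen on carbon under simple basic conditions. The forward steps need a base strong enough for elimination and halogen–metal exchange, which the MOM acetal must survive.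

**7 to aldehydes 5, 4, 3 and olivetol 1 (through 6 and 2).** The C1'–O bond is traced back to a C1'–CHO bond, replaced by oxygen through aryl migration to a peracid. The formyl group first enters 1 selectively at the position ortho to one hydroxyl and to the pentyl chain. It then distinguishes the two hydroxyls, because the ortho one is hydrogen-bonded and the para one is methylated to give 4. Finally it is exchanged for the oxygen that becomes the ether link. Mono-methylation of 1 before formylation would be statistical and the later acylation ambiguous.

**16 to alkylidene malonate 15 to dimethyl malonate 13 and keto acetal 14.** The ring O–C2 acyl bond and the C3=C4 double bond are cut. The two ester groups of 15 are identical, so one is always cis to the masked aldehyde arm and the alkene geometry cannot go wrong. The forward steps are a ketone Knoevenagel condensation and an acid-mediated ring closure.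

## Roads not taken

**Alternative 1:** The cut is inside ring B (C1'–C6' and C2'–C3'), so the ether oxygen is first attached to an sp3 malonate carbon. In the forward key step dimethyl 2-[5-(benzyloxy)-2-(diethylcarbamoyl)-3-methylphenoxy]propanedioate A1 adds in Michael fashion to (E)-non-3-en-2-one A2 under alkoxide. The methyl ketone then closes onto one ester (Claisen) to give cyclohexane-1,3-dione A3.
- Merits: no aryl–oxygen coupling is needed, the partners are cheap, and ring A enters with its C6 oxygen in place, so no C–H oxidation is required. It also avoids ynol ether 12 and the iridium step, and in robustness of individual reagents it is the better road.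
- Weak points: A1 is a tertiary, oxygen-substituted donor adding reversibly to a β-alkyl enone. A3 is not aromatic and needs ester removal and a separate dehydrogenation beside an electron-rich ring. The resulting resorcinol has two free hydroxyls (2' and 4') with no chelation handle to tell them apart. The diethylamide must later be displaced in the lactonisation, which is harder than with an ester, and the benzyl ether must be hydrogenolysed beside the enol lactone.
- Comparison: the chosen plan forms ring A directly aromatic, buys ring B intact as 1 and differentiates its oxygens through the hydrogen bond in 3, which gives a shorter sequence after the key step.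

**Alternative 2:** The cut removes the whole pyranone ring (C4–C4a, C8a–C1, O2–C3). In the forward key step fluoride releases an aryne from 5-(benzyloxy)-3-[2-(benzyloxy)-4-methoxy-6-pentylphenoxy]-2-(trimethylsilyl)phenyl trifluoromethanesulfonate A4. Under copper catalysis the acetylide of hept-1-yne A5 adds, the aryl–metal intermediate is trapped by carbon dioxide A6, and the carboxylate closes onto the alkyne to give isocoumarin A7.
- Merits: this is the most convergent end game. The lactone ring and its pentyl chain appear in one operation, where the chosen plan needs steps 12 and 13. The sense of addition should also be right, because the acetylide is expected at the aryne carbon remote from the aryloxy group, leaving the metal at C8a.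
- Weak points: A4 already contains the hindered diaryl ether, so the main problem is only moved into the precursor, which also needs adjacent silyl and triflate groups on a crowded ring. Protonation of the aryl–metal species competes with capture of A6, and 5-exo closure to an alkylidene phthalide competes with 6-endo closure, next to a bulky aryloxy group. Two benzyl ethers must then be removed beside the C3=C4 bond.
- Comparison: the chosen plan is longer after its key step, but its key step makes the ether-bearing ring from phenol 7 and a two-carbon reagent, and its regiochemistry rests on one strong electronic bias.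

**Alternative 3:** Four ring B bonds are cut (C5'–C6', C2'–C3', C4'–C5', C1'–C2'). In the forward key step irradiation of methyl 4-(benzyloxy)-2-{[2-(2-diazoacetyl)hept-1-en-1-yl]oxy}-6-methylbenzoate A8 triggers a Wolff rearrangement to a vinylketene, which adds methoxyethyne A9 in a [2+2] reaction. Heating opens the cyclobutenone, and six-electron electrocyclisation with tautomerisation gives phenol A10.
- Merits: the ring B oxygens emerge differentiated by mechanism (free OH at C2', methyl ether at C4' from A9). Ring A again carries its C6 oxygen from the start, and the ether is made as an enol ether, not by arene coupling. In oxygen differentiation and in avoiding late C–H oxidation this road is at least as good as the chosen one.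
- Weak points: A8 needs several steps and combines a hydrolytically labile β-aryloxy enone with a diazo group. A9 is volatile and must be prepared and handled cold. The photochemical step is awkward on scale, the β-aryloxy vinylketene may expel phenoxide, and the benzyl ether is again removed by hydrogenolysis.
- Comparison: the chosen plan also relies on a sensitive alkyne (12) and claims no advantage there. It sets against alternative 3 a purchased ring B (1) elaborated by classical steps, no diazo compound or photolysis, and fewer steps to the cycloaddition partners.

Key step: step 9

Assumption: N-methoxy-N-methylhexanamide 22 is treated as a purchasable building block (otherwise one amidation from hexanoyl chloride), and ynol ether 12 is carried into step 9 as a freshly prepared cold solution. Abbreviations: MOM = methoxymethyl; cod = 1,5-cyclooctadiene; dtbpy = 4,4'-di-tert-butyl-2,2'-bipyridine; pin = pinacolato; TsOH = p-toluenesulfonic acid; TFA = trifluoroacetic acid; mCPBA = 3-chloroperbenzoic acid.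

## Route

Step 1
Reactants: 1 olivetol (5-pentylbenzene-1,3-diol)
Product: 3 2,4-dihydroxy-6-pentylbenzaldehyde, via aryl iminium chloride 2 (not isolated)
Conditions: POCl3, DMF, 0 °C → rt; then H2O, NaOAc, 50 °C
Reagents that add atoms: N,N-dimethylformamide, CN(C)C=O (formyl carbon); water, O (carbonyl oxygen); phosphoryl chloride, ClP(Cl)(Cl)=O (chloride of 2 only)
Why: Vilsmeier–Haack formylation; the chloroiminium ion attacks the resorcinol carbon that is para to one hydroxyl, ortho to the other and next to the alkyl chain (not the carbon between the two hydroxyls), as is usual for 5-alkylresorcinols, and hydrolysis of 2 releases the aldehyde.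

Step 2
Reactants: 3 2,4-dihydroxy-6-pentylbenzaldehyde
Product: 4 2-hydroxy-4-methoxy-6-pentylbenzaldehyde
Conditions: MeI (1.05 equiv), K2CO3, acetone, rt
Reagents that add atoms: iodomethane, CI
Why: Williamson etherification; the 2-OH is tied up in a hydrogen bond to the formyl group and is less acidic and less nucleophilic, so one equivalent of MeI should methylate the para hydroxyl selectively, as is standard for 2,4-dihydroxybenzaldehydes.

Step 3
Reactants: 4 2-hydroxy-4-methoxy-6-pentylbenzaldehyde
Product: 5 4-methoxy-2-(methoxymethoxy)-6-pentylbenzaldehyde
Conditions: NaH, DMF, 0 °C; MOMCl, 0 °C → rt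
Reagents that add atoms: chloromethyl methyl ether, COCCl
Why: Williamson-type acetal protection after full deprotonation of the chelated phenol; MOM is chosen because it survives n-BuLi, LiN(i-Pr)2, heat and the iridium catalyst, has no aryl C–H bonds of its own and leaves in the final acid step.

Step 4
Reactants: 5 4-methoxy-2-(methoxymethoxy)-6-pentylbenzaldehyde
Product: 7 4-methoxy-2-(methoxymethoxy)-6-pentylphenol, via aryl formate 6 (not isolated)
Conditions: mCPBA, NaHCO3, CH2Cl2, 0 °C → rt; then K2CO3 (cat.), MeOH, rt
Reagents that add atoms: 3-chloroperbenzoic acid, OOC(=O)c1cccc(Cl)c1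
Why: Baeyer–Villiger (Dakin-type) oxidation; the aryl group with ortho and para oxygen donors migrates in the Criegee intermediate to give formate 6, which mild methanolysis cleaves to the phenol while the buffered medium keeps the MOM acetal intact.

Step 5
Reactants: 7 4-methoxy-2-(methoxymethoxy)-6-pentylphenol; 8 trichloroethylene
Product: 9 2-[(E)-1,2-dichloroethenoxy]-5-methoxy-1-(methoxymethoxy)-3-pentylbenzene
Conditions: K2CO3, DMF, 70 °C
Reagents that add atoms: none
Why: Base-mediated dehydrochlorination of 8 gives dichloroacetylene in situ, to which the phenoxide adds in anti fashion, giving the (E)-1,2-dichlorovinyl ether; this is the standard entry to aryl ynol ethers and tolerates ortho substituents because the electrophile is linear and small.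

Step 6
Reactants: 9 2-[(E)-1,2-dichloroethenoxy]-5-methoxy-1-(methoxymethoxy)-3-pentylbenzene
Product: 12 2-(ethynyloxy)-5-methoxy-1-(methoxymethoxy)-3-pentylbenzene, via aryloxy chloroacetylene 10 (not isolated), via lithium aryloxyacetylide 11 (not isolated)
Conditions: n-BuLi (2.2 equiv), Et2O, −78 → −40 °C; then H2O, −78 °C; kept cold in solution
Reagents that add atoms: n-butyllithium, [Li]CCCC (lithium of 11 only)
Why: Vinylic deprotonation and β-elimination of LiCl give 10, chlorine–lithium exchange gives 11 and cold protonation gives the terminal ynol ether (the usual dichlorovinyl ether to alkynyl ether sequence); at −78 °C these events should outrun ring lithiation next to the MOM group.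

Step 7
Reactants: 13 dimethyl malonate; 14 4,4-dimethoxybutan-2-one
Product: 15 dimethyl 2-(4,4-dimethoxybutan-2-ylidene)propanedioate
Conditions: TiCl4, pyridine, THF, 0 °C → rt
Reagents that add atoms: none
Why: Knoevenagel condensation of a malonate with a ketone under TiCl4/pyridine, the usual conditions for ketones; the two esters are identical, so one is always cis to the acetal arm, and any enol ether formed from the acetal should converge on the same pyranone in step 8.

Step 8
Reactants: 15 dimethyl 2-(4,4-dimethoxybutan-2-ylidene)propanedioate
Product: 16 methyl 4-methyl-2-oxo-2H-pyran-3-carboxylate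
Conditions: TsOH·H2O (1 equiv), PhMe, 90 °C, MeOH distilled off
Reagents that add atoms: water, O
Why: Acid unmasks the acetal as an aldehyde/dienol, which closes onto the cis ester with loss of methanol (enol lactonisation of a 5-oxopent-2-enoate equivalent), the classical construction of 2-pyranone-3-carboxylates.

Step 9
Reactants: 12 2-(ethynyloxy)-5-methoxy-1-(methoxymethoxy)-3-pentylbenzene; 16 methyl 4-methyl-2-oxo-2H-pyran-3-carboxylate
Product: 18 methyl 2-[4-methoxy-2-(methoxymethoxy)-6-pentylphenoxy]-6-methylbenzoate, via bridged bicyclic lactone 17 (not isolated)
Conditions: PhMe, 90 °C, Ar; 12 added slowly to 16 (1.5 equiv)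
Reagents that add atoms: none
Why: This is the inverse-electron-demand Diels–Alder benzannulation of a 2-pyranone-3-carboxylate with a heteroatom-substituted alkyne, known for ynamines, alkoxyalkynes and ketene acetals and run here with an aryl ynol ether. Bond formation is asynchronous: the nucleophilic CH terminus of 12 attacks C6 of 16, the diene end that is the vinylogous acceptor position of both carbonyl groups, while the oxygen-stabilised alkyne carbon closes onto the ester-bearing C3. This polarity match fixes the regiochemistry, so the aryloxy group ends up ortho to the ester (new bonds C6–C7 and C8–C8a in isocoumarin numbering) and not meta to it. Ring A is closed by an intermolecular [4+2] cycloaddition that gives the 2-oxabicyclo[2.2.2]octadienone 17, and retro-[4+2] loss of CO2 from 17 turns the six carbons directly into an arene with no oxidant and no elimination step. No stereocentre has to be controlled, since the two bridgehead centres of 17 vanish on aromatisation. Besides regiochemistry the step needs cycloaddition to beat self-reaction of 12; the flanking MOM-oxy and pentyl groups shield the alkyne, an aryl ynol ether has no retro-ene path to a ketene, and slow addition to excess 16 keeps its concentration low. The 4-methyl group sits on a diene carbon that forms no bond and becomes the benzylic methyl used in step 12.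

Step 10
Reactants: 18 methyl 2-[4-methoxy-2-(methoxymethoxy)-6-pentylphenoxy]-6-methylbenzoate
Product: 20 methyl 4-hydroxy-2-[4-methoxy-2-(methoxymethoxy)-6-pentylphenoxy]-6-methylbenzoate, via aryl pinacol boronate 19 (not isolated)
Conditions: [Ir(OMe)(cod)]2 (1.5 mol %), dtbpy (3 mol %), B2pin2 (1.0 equiv), THF, 80 °C; then 30% H2O2, aq. NaOH, 0 °C
Reagents that add atoms: bis(pinacolato)diboron, CC1(C)OB(OC1(C)C)B1OC(C)(C)C(C)(C)O1 (boron of 19 only); hydrogen peroxide, OO (phenol oxygen)
Why: Iridium-catalysed C–H borylation is sterically governed: on ring A only the C–H para to the ester has no ortho substituent and both ring B C–H bonds lie between two substituents, so a single boronate 19 is expected; cold alkaline peroxide then exchanges boron for oxygen at the same carbon while the doubly ortho-substituted methyl ester and the MOM acetal should survive.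

Step 11
Reactants: 20 methyl 4-hydroxy-2-[4-methoxy-2-(methoxymethoxy)-6-pentylphenoxy]-6-methylbenzoate
Product: 21 methyl 4-(methoxymethoxy)-2-[4-methoxy-2-(methoxymethoxy)-6-pentylphenoxy]-6-methylbenzoate
Conditions: NaH, THF/DMF, 0 °C; MOMCl, 0 °C → rt
Reagents that add atoms: chloromethyl methyl ether, COCCl
Why: Williamson-type acetal protection of an unhindered, acidic para-hydroxybenzoate phenol; it is needed because a phenoxide conjugated with the ester would weaken the benzylic acidity used in step 12.

Step 12
Reactants: 21 methyl 4-(methoxymethoxy)-2-[4-methoxy-2-(methoxymethoxy)-6-pentylphenoxy]-6-methylbenzoate; 22 N-methoxy-N-methylhexanamide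
Product: 25 methyl 4-(methoxymethoxy)-2-[4-methoxy-2-(methoxymethoxy)-6-pentylphenoxy]-6-(2-oxoheptyl)benzoate, via benzylic lithium species 23 (not isolated), via lithium tetrahedral adduct 24 (not isolated)
Conditions: LiN(i-Pr)2 (1.2 equiv), THF, −78 °C; then 22, −78 → −20 °C; sat. aq. NH4Cl
Reagents that add atoms: lithium diisopropylamide, [Li]N(C(C)C)C(C)C (lithium of 23 and 24 only)
Why: Lateral lithiation of an ortho-toluate ester (the benzylic anion is stabilised by the ester, which is itself shielded by two ortho groups) followed by acylation with a Weinreb amide, whose chelated adduct 24 releases the ketone only on quench and so prevents double addition; this is the standard route from orsellinate-type esters to 3-alkylisocoumarin precursors.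

Step 13
Reactants: 25 methyl 4-(methoxymethoxy)-2-[4-methoxy-2-(methoxymethoxy)-6-pentylphenoxy]-6-(2-oxoheptyl)benzoate
Product: 27 6-hydroxy-8-(2-hydroxy-4-methoxy-6-pentylphenoxy)-3-pentyl-1H-isochromen-1-one, via bis-phenol keto ester 26 (not isolated)
Conditions: TFA, CH2Cl2, 0 → 40 °C; aqueous work-up
Reagents that add atoms: none
Why: Acid cleaves both MOM acetals (giving 26) and catalyses enol lactonisation of the 2-oxoheptyl ketone onto the neighbouring ester with loss of methanol; the six-membered closure to the conjugated isocoumarin should be faster than seven-membered closure by the ring B phenol, and the aryl methyl ether is inert to TFA.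

## Compound list

1 | olivetol (5-pentylbenzene-1,3-diol) | CCCCCc1cc(O)cc(O)c1 | starting material
2 | N-[(2,4-dihydroxy-6-pentylphenyl)methylidene]-N-methylmethanaminium chloride | CCCCCc1cc(O)cc(O)c1C=[N+](C)C.[Cl-] | intermediate (not isolated)
3 | 2,4-dihydroxy-6-pentylbenzaldehyde | CCCCCc1cc(O)cc(O)c1C=O | intermediate
4 | 2-hydroxy-4-methoxy-6-pentylbenzaldehyde | CCCCCc1cc(OC)cc(O)c1C=O | intermediate
5 | 4-methoxy-2-(methoxymethoxy)-6-pentylbenzaldehyde | CCCCCc1cc(OC)cc(OCOC)c1C=O | intermediate
6 | 4-methoxy-2-(methoxymethoxy)-6-pentylphenyl formate | CCCCCc1cc(OC)cc(OCOC)c1OC=O | intermediate (not isolated)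
7 | 4-methoxy-2-(methoxymethoxy)-6-pentylphenol | CCCCCc1cc(OC)cc(OCOC)c1O | intermediate
8 | trichloroethylene | ClC=C(Cl)Cl | starting material
9 | 2-[(E)-1,2-dichloroethenoxy]-5-methoxy-1-(methoxymethoxy)-3-pentylbenzene | Cl/C=C(/Cl)Oc1c(OCOC)cc(OC)cc1CCCCC | intermediate
10 | 2-[(chloroethynyl)oxy]-5-methoxy-1-(methoxymethoxy)-3-pentylbenzene | ClC#COc1c(OCOC)cc(OC)cc1CCCCC | intermediate (not isolated)
11 | lithium [4-methoxy-2-(methoxymethoxy)-6-pentylphenoxy]acetylide | [Li]C#COc1c(OCOC)cc(OC)cc1CCCCC | intermediate (not isolated)
12 | 2-(ethynyloxy)-5-methoxy-1-(methoxymethoxy)-3-pentylbenzene | C#COc1c(OCOC)cc(OC)cc1CCCCC | intermediate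
13 | dimethyl malonate | COC(=O)CC(=O)OC | starting material
14 | 4,4-dimethoxybutan-2-one | CC(=O)CC(OC)OC | starting material
15 | dimethyl 2-(4,4-dimethoxybutan-2-ylidene)propanedioate | COC(=O)C(C(=O)OC)=C(C)CC(OC)OC | intermediate
16 | methyl 4-methyl-2-oxo-2H-pyran-3-carboxylate | COC(=O)c1c(C)ccoc1=O | intermediate
17 | methyl 8-[4-methoxy-2-(methoxymethoxy)-6-pentylphenoxy]-5-methyl-3-oxo-2-oxabicyclo[2.2.2]octa-5,7-diene-4-carboxylate (racemic; the two bridgehead centres are locked to each other by the bicycle) | COC(=O)C12C(C)=CC(OC1=O)C=C2Oc1c(OCOC)cc(OC)cc1CCCCC | intermediate (not isolated)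
18 | methyl 2-[4-methoxy-2-(methoxymethoxy)-6-pentylphenoxy]-6-methylbenzoate | COC(=O)c1c(C)cccc1Oc1c(OCOC)cc(OC)cc1CCCCC | intermediate
19 | methyl 2-[4-methoxy-2-(methoxymethoxy)-6-pentylphenoxy]-6-methyl-4-(4,4,5,5-tetramethyl-1,3,2-dioxaborolan-2-yl)benzoate | COC(=O)c1c(C)cc(B2OC(C)(C)C(C)(C)O2)cc1Oc1c(OCOC)cc(OC)cc1CCCCC | intermediate (not isolated)
20 | methyl 4-hydroxy-2-[4-methoxy-2-(methoxymethoxy)-6-pentylphenoxy]-6-methylbenzoate | COC(=O)c1c(C)cc(O)cc1Oc1c(OCOC)cc(OC)cc1CCCCC | intermediate
21 | methyl 4-(methoxymethoxy)-2-[4-methoxy-2-(methoxymethoxy)-6-pentylphenoxy]-6-methylbenzoate | COC(=O)c1c(C)cc(OCOC)cc1Oc1c(OCOC)cc(OC)cc1CCCCC | intermediate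
22 | N-methoxy-N-methylhexanamide | CCCCCC(=O)N(C)OC | starting material
23 | {5-(methoxymethoxy)-2-(methoxycarbonyl)-3-[4-methoxy-2-(methoxymethoxy)-6-pentylphenoxy]phenyl}methyllithium | [Li]Cc1cc(OCOC)cc(Oc2c(OCOC)cc(OC)cc2CCCCC)c1C(=O)OC | intermediate (not isolated)
24 | lithium alkoxide of methyl 2-{2-hydroxy-2-[methoxy(methyl)amino]heptyl}-4-(methoxymethoxy)-6-[4-methoxy-2-(methoxymethoxy)-6-pentylphenoxy]benzoate (racemic) | CCCCCC(O[Li])(Cc1cc(OCOC)cc(Oc2c(OCOC)cc(OC)cc2CCCCC)c1C(=O)OC)N(C)OC | intermediate (not isolated)
25 | methyl 4-(methoxymethoxy)-2-[4-methoxy-2-(methoxymethoxy)-6-pentylphenoxy]-6-(2-oxoheptyl)benzoate | COC(=O)c1c(CC(=O)CCCCC)cc(OCOC)cc1Oc1c(OCOC)cc(OC)cc1CCCCC | intermediate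
26 | methyl 4-hydroxy-2-(2-hydroxy-4-methoxy-6-pentylphenoxy)-6-(2-oxoheptyl)benzoate | COC(=O)c1c(CC(=O)CCCCC)cc(O)cc1Oc1c(O)cc(OC)cc1CCCCC | intermediate (not isolated)
27 | 6-hydroxy-8-(2-hydroxy-4-methoxy-6-pentylphenoxy)-3-pentyl-1H-isochromen-1-one | CCCCCc1cc2cc(O)cc(Oc3c(O)cc(OC)cc3CCCCC)c2c(=O)o1 | target

## Step count and least certain steps

Total: 13 steps. Longest linear sequence: 11 steps (steps 1–6 and 9–13, from olivetol 1). The pyranone branch is 2 steps (7–8).

**Step 9 (key step).** The most likely failure is self-reaction (oligomerisation, adventitious hydration) of ynol ether 12 outrunning the cycloaddition. An aryloxyalkyne is a weaker donor than an ynamine or a ketene acetal, and the 4-methyl group makes 16 a slightly poorer acceptor, so the temperature needed may exceed what 12 tolerates. Within the same approach, a mild chelating Lewis acid such as Yb(fod)3 (fod = 6,6,7,7,8,8,8-heptafluoro-2,2-dimethyloctane-3,5-dionate) could be tried to lower the temperature. The fallback gives up the cycloaddition and makes the ether by copper-mediated Ullmann coupling. It sets out from phenol 7, which is coupled with commercial methyl 2-bromo-6-methylbenzoate (COC(=O)c1c(C)cccc1Br) under CuI, picolinic acid, K3PO4, DMSO, 90 °C. This ligand system is suited to ortho-substituted partners, and the route is rejoined at 18. No compound outside the list is made (entry F0).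

**Step 6.** The most likely failure is loss of the terminal ynol ether during work-up and concentration, since it is sensitive to acid, heat and high concentration. Prolonged exposure to n-BuLi could also cause ring lithiation between the two oxygens. The fallback sets out from 9 and uses the same elimination and exchange, but acetylide 11 is capped with Me3SiCl to give trimethyl{[4-methoxy-2-(methoxymethoxy)-6-pentylphenoxy]ethynyl}silane F1. This compound should tolerate chromatography and storage. Desilylation with catalytic K2CO3 in MeOH at 0 °C releases the alkyne immediately before use, returning to the route at 12.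

**Step 8.** The most likely failure is slow opening of the acetal. That would force hot acid, under which ester hydrolysis with decarboxylation and retro-Knoevenagel cleavage compete with ring closure. The fallback sets out from 13, which is condensed with acetone (TiCl4, pyridine, as in step 7) to give dimethyl 2-(propan-2-ylidene)propanedioate F2. Vinylogous aminomethylenation with N,N-dimethylformamide dimethyl acetal (PhMe, 100 °C) gives dimethyl 2-[(3E)-4-(dimethylamino)but-3-en-2-ylidene]propanedioate F3. Its enamine is hydrolysed and lactonised in aqueous AcOH at moderate temperature, conditions much milder than acetal opening, rejoining the route at 16.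

**Step 13.** Two processes may interfere. The methoxymethyl cation released on acetal cleavage may re-add to the electron-rich rings. Enol lactonisation may also be incomplete, or the ring B phenol may close onto the ester to give a seven-membered aryl lactone. The fallback sets out from 25 and separates the events, with ring closure first while both phenols are still protected:
- SN2 demethylation of the hindered ester with LiI in pyridine (reflux) gives 4-(methoxymethoxy)-2-[4-methoxy-2-(methoxymethoxy)-6-pentylphenoxy]-6-(2-oxoheptyl)benzoic acid F4.
- Ac2O/pyridine at rt dehydrates the keto acid through its mixed anhydride to 6-(methoxymethoxy)-8-[4-methoxy-2-(methoxymethoxy)-6-pentylphenoxy]-3-pentyl-1H-isochromen-1-one F5.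
- HCl in MeOH then removes both acetals, with the cation trapped by solvent and no free ester left for the ring B phenol to attack, arriving at 27.

## Further compounds

F0 | step 9 | none | none
F1 | step 6 | trimethyl{[4-methoxy-2-(methoxymethoxy)-6-pentylphenoxy]ethynyl}silane | C[Si](C)(C)C#COc1c(OCOC)cc(OC)cc1CCCCC
F2 | step 8 | dimethyl 2-(propan-2-ylidene)propanedioate | COC(=O)C(C(=O)OC)=C(C)C
F3 | step 8 | dimethyl 2-[(3E)-4-(dimethylamino)but-3-en-2-ylidene]propanedioate | COC(=O)C(C(=O)OC)=C(C)/C=C/N(C)C
F4 | step 13 | 4-(methoxymethoxy)-2-[4-methoxy-2-(methoxymethoxy)-6-pentylphenoxy]-6-(2-oxoheptyl)benzoic acid | OC(=O)c1c(CC(=O)CCCCC)cc(OCOC)cc1Oc1c(OCOC)cc(OC)cc1CCCCC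
F5 | step 13 | 6-(methoxymethoxy)-8-[4-methoxy-2-(methoxymethoxy)-6-pentylphenoxy]-3-pentyl-1H-isochromen-1-one | CCCCCc1cc2cc(OCOC)cc(Oc3c(OCOC)cc(OC)cc3CCCCC)c2c(=O)o1
A1 | alternative 1 | dimethyl 2-[5-(benzyloxy)-2-(diethylcarbamoyl)-3-methylphenoxy]propanedioate | COC(=O)C(Oc1cc(OCc2ccccc2)cc(C)c1C(=O)N(CC)CC)C(=O)OC
A2 | alternative 1 | (E)-non-3-en-2-one | CCCCC/C=C/C(C)=O
A3 | alternative 1 | methyl 1-[5-(benzyloxy)-2-(diethylcarbamoyl)-3-methylphenoxy]-2,4-dioxo-6-pentylcyclohexane-1-carboxylate (diastereomer mixture) | CCCCCC1CC(=O)CC(=O)C1(Oc1cc(OCc2ccccc2)cc(C)c1C(=O)N(CC)CC)C(=O)OC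
A4 | alternative 2 | 5-(benzyloxy)-3-[2-(benzyloxy)-4-methoxy-6-pentylphenoxy]-2-(trimethylsilyl)phenyl trifluoromethanesulfonate | C[Si](C)(C)c1c(OS(=O)(=O)C(F)(F)F)cc(OCc2ccccc2)cc1Oc1c(OCc2ccccc2)cc(OC)cc1CCCCC
A5 | alternative 2 | hept-1-yne | CCCCCC#C
A6 | alternative 2 | carbon dioxide | O=C=O
A7 | alternative 2 | 6-(benzyloxy)-8-[2-(benzyloxy)-4-methoxy-6-pentylphenoxy]-3-pentyl-1H-isochromen-1-one | CCCCCc1cc2cc(OCc3ccccc3)cc(Oc3c(OCc4ccccc4)cc(OC)cc3CCCCC)c2c(=O)o1
A8 | alternative 3 | methyl 4-(benzyloxy)-2-{[2-(2-diazoacetyl)hept-1-en-1-yl]oxy}-6-methylbenzoate | CCCCCC(=COc1cc(OCc2ccccc2)cc(C)c1C(=O)OC)C(=O)C=[N+]=[N-]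
A9 | alternative 3 | methoxyethyne | COC#C
A10 | alternative 3 | methyl 4-(benzyloxy)-2-(2-hydroxy-4-methoxy-6-pentylphenoxy)-6-methylbenzoate | CCCCCc1cc(OC)cc(O)c1Oc1cc(OCc2ccccc2)cc(C)c1C(=O)OC
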